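## Structural features

The target is a chroman: aromatic ring A (C4a, C5, C6, C7, C8, C8a) is fused through C4a–C8a to dihydropyran ring B (O1, C2, C3, C4, C4a, C8a). Ring A is a fully differentiated hydroquinone: O1 on C8a and the free hydroxyl on C6 are para, methyl groups sit on C5 and C8, and C7 carries the only aromatic hydrogen. C2 is the single stereocenter, a quaternary carbon bearing O1, a methyl group, the ring methylene C3 and the chain methylene C1′. It must be R, and its two methylene arms first differ three bonds away, so there is no neighbouring stereocenter or steric bias to relay from. The side chain on C2 is a 4,8,12-trimethyltrideca-3,7,11-trienyl unit with 3′E and 7′E trisubstituted olefins; once it is in place this skipped polyene rules out hydrogenation, electrophilic halogenation and strong acid (cation–olefin cyclisation). The free 6-chromanol is easily oxidised to the quinone under basic aerobic conditions. The key step exploits the fact that C4–C3–C2(CH3)–C1′…C13′ is, carbon for carbon, an all-E geranylgeranyl chain whose oxygen sits on the tertiary end (C2) of its terminal allyl unit instead of the primary end (C4): if C3–C4 is read as a vinyl group, O1–C2 is a branched allylic C–O bond. The real difficulty is to create the oxygenated quaternary C2 as one enantiomer while the intact triene is carried along, without a separately made chiral chroman building block.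

## Logic of the disconnections

9 to 8: the O–Si bond on the C6 oxygen is cut. This only masks the oxidation-prone chromanol through the metal-catalysed steps. The forward step must cleave the silyl ether without base-induced aerobic oxidation of the phenol and without touching the triene.

8 to 6 (through 7): the C4–C4a bond is cut. This opens ring B and exposes C3–C4 as a monosubstituted vinyl group on C2 and C4a as an aryl bromide, so 8 becomes an acyclic allyl aryl ether. The forward step needs anti-Markovnikov hydroboration of the one monosubstituted olefin in the presence of three trisubstituted ones, then an intramolecular sp3–sp2 coupling that closes a six-membered ring faster than β-hydride elimination.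

6 to 3 and 5 (key disconnection): the O1–C2 bond is cut with allylic transposition of the oxygen from C2 to C4. This splits the molecule into an achiral C8 phenol and an achiral C20 allyl carbonate that already holds every chain carbon and both E olefins. The stereocenter, the tertiary ether bond and the union of the two halves are therefore all assigned to one catalytic step. The forward step must attack the fully substituted allyl terminus rather than the primary one, select one enantioface, and leave the aryl C–Br bond alone.

5 to 4: the carbonate C–O bond is cut, which returns the purchasable all-E C20 allylic alcohol. The forward step must acylate without allylic rearrangement.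

3 to 2 to 1: the C–Br bond and then the O–Si bond are cut. Because 1 is symmetric, mono-silylation can give only one product, and the remaining free hydroxyl then directs bromine to its only open ortho position, which is the future C4a. The forward steps need mono-selectivity in the silylation and ortho-to-hydroxyl selectivity in the bromination.

## Other disconnections considered

Alternative 1: (the first that comes to mind) cut C1′–C2′. A preformed chroman that already carries the stereocenter, tert-butyldimethyl{[(2S)-2,5,8-trimethyl-2-[(phenylsulfonyl)methyl]-3,4-dihydro-2H-chromen-6-yl]oxy}silane A1, would be deprotonated and alkylated with (2E,6E)-farnesyl bromide A2 to give sulfone A3, followed by reductive desulfonylation and desilylation. The key bond is formed away from the difficulty: C2 would have to be set beforehand in a separate multi-step asymmetric synthesis or resolution of A1, since the 5,8-dimethyl series is not sold in chiral form. Reductive desulfonylation next to three olefins risks double-bond migration or reduction, and the count exceeds the chosen plan by several steps.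

Alternative 2: cut O1–C2 by protonation of an olefin (biomimetic). Friedel–Crafts C-allylation of 1 would give 2,5-dimethyl-3-[(2E,6E,10E)-3,7,11,15-tetramethylhexadeca-2,6,10,14-tetraen-1-yl]benzene-1,4-diol A4, and a chiral Brønsted acid would then have to effect the 6-endo hydroalkoxylation to 9. The acid would have to protonate one of four nearly identical trisubstituted olefins and distinguish CH3 from CH2 at an open tertiary cation, with no covalent element to fix the face, while cation–olefin cyclisation of the chain competes. Mono-C-allylation of 1 is itself unselective. The chosen plan replaces this with a ligand-controlled ion-pair capture in which the olefins are bystanders.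

Alternative 3: cut C4–C4a and O1–C8a together through a spirodienone. The chain would first be attached para to the hydroxyl, as in 4-[(3R,6E,10E)-3-hydroxy-3,7,11,15-tetramethylhexadeca-6,10,14-trien-1-yl]-2,5-dimethylphenol A5. Oxidative dearomatisation with PhI(OAc)2 would give the spiro ether (2R)-2,6,9-trimethyl-2-[(3E,7E)-4,8,12-trimethyltrideca-3,7,11-trien-1-yl]-1-oxaspiro[4.5]deca-6,9-dien-8-one A6, and an acid-induced dienone–phenol 1,2-shift of C4 from C8a to C4a would give 9. The connectivity logic is attractive, but the key step only retains C2 and does not create it. The stereocenter would need its own asymmetric epoxidation and reductive opening sequence before the arene is attached, and the 1,2-shift exposes the polyene to acid. The route is longer and the key step does not carry the stereochemical problem.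

Key step: step 4

Assumption: the sense of asymmetric induction in step 4 is assigned by analogy with E-configured 3,3-disubstituted allyl carbonates. Both antipodes of the diphosphine ligand are commercial, so the antipode that delivers the 3R ether 6 is the one to be used if the assignment proves reversed.

## Route

Step 1
Reactants: 1 2,5-dimethylbenzene-1,4-diol
Product: 2 4-[(tert-butyldimethylsilyl)oxy]-2,5-dimethylphenol
Conditions: TBSCl (0.5 equiv), imidazole, DMF, 0 °C to rt; excess 1 recovered
Reagents that add atoms: tert-butyldimethylsilyl chloride, CC(C)(C)[Si](C)(C)Cl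
Why: Silylation of a phenol with a silyl chloride and imidazole; 1 is symmetric, so only one mono-silyl ether can form, and using 1 in excess should keep bis-silylation low; no stereocenter is formed.

Step 2
Reactants: 2 4-[(tert-butyldimethylsilyl)oxy]-2,5-dimethylphenol
Product: 3 2-bromo-4-[(tert-butyldimethylsilyl)oxy]-3,6-dimethylphenol
Conditions: NBS (1.0 equiv), i-Pr2NH (10 mol%), CH2Cl2, −20 °C to 0 °C, dark
Reagents that add atoms: N-bromosuccinimide, O=C1CCC(=O)N1Br
Why: Amine-mediated ortho-bromination of a phenol (electrophilic aromatic substitution); the free hydroxyl is the strongest activator, its para position is blocked and one ortho position bears methyl, so bromine should enter at the only open position ortho to it, while the bulkier and weaker silyloxy director leaves the other C–H untouched.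

Step 3
Reactants: 4 (2E,6E,10E)-3,7,11,15-tetramethylhexadeca-2,6,10,14-tetraen-1-ol
Product: 5 methyl (2E,6E,10E)-3,7,11,15-tetramethylhexadeca-2,6,10,14-tetraen-1-yl carbonate
Conditions: ClCO2Me, pyridine, CH2Cl2, 0 °C
Reagents that add atoms: methyl chloroformate, COC(=O)Cl
Why: Acylation of a primary allylic alcohol with a chloroformate; pyridine scavenges HCl, so the allylic system and the E olefins should not rearrange.

Step 4
Reactants: 3 2-bromo-4-[(tert-butyldimethylsilyl)oxy]-3,6-dimethylphenol; 5 methyl (2E,6E,10E)-3,7,11,15-tetramethylhexadeca-2,6,10,14-tetraen-1-yl carbonate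
Product: 6 tert-butyl{3-bromo-2,5-dimethyl-4-{[(3R,6E,10E)-3,7,11,15-tetramethylhexadeca-1,6,10,14-tetraen-3-yl]oxy}phenoxy}dimethylsilane
Conditions: Pd2(dba)3·CHCl3 (2.5 mol%), (R,R)-DACH-phenyl Trost ligand (7.5 mol%), degassed CH2Cl2, 0 °C to rt
Reagents that add atoms: none
Why: Palladium-catalysed asymmetric allylic etherification (Tsuji–Trost type), used here in its known form for phenols and E-configured 3,3-disubstituted allyl carbonates. Zerovalent palladium ionises 5 with inversion to a cationic η3-allyl complex (chain syn, methyl anti, as fixed by the 2E geometry) and liberates CO2 and methoxide, which deprotonates 3. The phenoxide then attacks outer-sphere, anti to palladium, at the more substituted allyl terminus, where positive charge is concentrated and the Pd–C bond is longest in complexes of the twofold-symmetric bis(diphenylphosphinobenzoyl)diamine ligand; this forms O1–C2 and leaves C3–C4 as a vinyl group. No ring is closed. The new stereocenter (C3 of the chain, the future C2) is controlled only by the ligand: the two diastereomeric η3 complexes interconvert by η3–η1–η3 slippage at the unsubstituted terminus faster than they are captured, and the chiral pocket selects the face, the ligand antipode being chosen to give 3R. The step needs branched over linear regioselectivity, enantioface selectivity and chemoselectivity for C–O ionisation over insertion into C–Br; the first two rest on the ligand and the E geometry of 5, the third on the inertness of an electron-rich aryl bromide with two ortho substituents toward a triarylphosphine–palladium complex at 0 °C to rt. C-Allylation is excluded because both ortho positions and the para position of 3 are substituted. The tertiary ether is the kinetic product, so the reaction should be stopped at full conversion of 3 and kept cold to prevent palladium-mediated re-ionisation to the linear ether.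

Step 5
Reactants: 6 tert-butyl{3-bromo-2,5-dimethyl-4-{[(3R,6E,10E)-3,7,11,15-tetramethylhexadeca-1,6,10,14-tetraen-3-yl]oxy}phenoxy}dimethylsilane
Product: 8 tert-butyldimethyl{[(2R)-2,5,8-trimethyl-2-[(3E,7E)-4,8,12-trimethyltrideca-3,7,11-trien-1-yl]-3,4-dihydro-2H-chromen-6-yl]oxy}silane, via B-alkyl-9-BBN adduct 7 (not isolated)
Conditions: 9-BBN dimer (0.65 equiv), THF, 0 °C to rt; then Pd(OAc)2 (5 mol%), SPhos (10 mol%), aq K3PO4 (3 equiv), THF, 65 °C, 0.02 M
Reagents that add atoms: none
Why: Hydroboration followed by intramolecular B-alkyl Suzuki–Miyaura coupling: 9-BBN should add boron to the terminal carbon of the monosubstituted vinyl group far faster than to the three trisubstituted olefins, giving 7; oxidative addition of the aryl bromide, base-assisted transmetalation of the primary alkyl group and reductive elimination from a seven-membered palladacycle close ring B at C4–C4a, the bulky biarylphosphine favouring reductive elimination over β-hydride elimination. No bond to C2 is made or broken, so its configuration is retained (descriptor R in 8).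

Step 6
Reactants: 8 tert-butyldimethyl{[(2R)-2,5,8-trimethyl-2-[(3E,7E)-4,8,12-trimethyltrideca-3,7,11-trien-1-yl]-3,4-dihydro-2H-chromen-6-yl]oxy}silane
Product: 9 (2R)-2,5,8-trimethyl-2-[(3E,7E)-4,8,12-trimethyltrideca-3,7,11-trien-1-yl]-3,4-dihydro-2H-chromen-6-ol
Conditions: TBAF (1.2 equiv), AcOH (1.2 equiv), THF, 0 °C, argon
Reagents that add atoms: none
Why: Fluoride-induced cleavage of an aryl silyl ether; the acetic acid buffer keeps the liberated chromanol protonated and so suppresses its aerobic oxidation, and neither reagent touches the triene or C2.

## Compound list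

1 | 2,5-dimethylbenzene-1,4-diol | Cc1cc(O)c(C)cc1O | starting material
2 | 4-[(tert-butyldimethylsilyl)oxy]-2,5-dimethylphenol | Cc1cc(O[Si](C)(C)C(C)(C)C)c(C)cc1O | intermediate
3 | 2-bromo-4-[(tert-butyldimethylsilyl)oxy]-3,6-dimethylphenol | Cc1cc(O[Si](C)(C)C(C)(C)C)c(C)c(Br)c1O | intermediate
4 | (2E,6E,10E)-3,7,11,15-tetramethylhexadeca-2,6,10,14-tetraen-1-ol | CC(C)=CCC/C(C)=C/CC/C(C)=C/CC/C(C)=C/CO | starting material
5 | methyl (2E,6E,10E)-3,7,11,15-tetramethylhexadeca-2,6,10,14-tetraen-1-yl carbonate | CC(C)=CCC/C(C)=C/CC/C(C)=C/CC/C(C)=C/COC(=O)OC | intermediate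
6 | tert-butyl{3-bromo-2,5-dimethyl-4-{[(3R,6E,10E)-3,7,11,15-tetramethylhexadeca-1,6,10,14-tetraen-3-yl]oxy}phenoxy}dimethylsilane | C=C[C@@](C)(CC/C=C(\C)CC/C=C(\C)CCC=C(C)C)Oc1c(Br)c(C)c(O[Si](C)(C)C(C)(C)C)cc1C | intermediate
7 | 9-[(3S,6E,10E)-3-{2-bromo-4-[(tert-butyldimethylsilyl)oxy]-3,6-dimethylphenoxy}-3,7,11,15-tetramethylhexadeca-6,10,14-trien-1-yl]-9-borabicyclo[3.3.1]nonane (same spatial arrangement as 6; the descriptor changes because boron ranks below carbon) | C1CCC2CCCC1B2CC[C@@](C)(CC/C=C(\C)CC/C=C(\C)CCC=C(C)C)Oc1c(Br)c(C)c(O[Si](C)(C)C(C)(C)C)cc1C | intermediate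
8 | tert-butyldimethyl{[(2R)-2,5,8-trimethyl-2-[(3E,7E)-4,8,12-trimethyltrideca-3,7,11-trien-1-yl]-3,4-dihydro-2H-chromen-6-yl]oxy}silane | CC(C)=CCC/C(C)=C/CC/C(C)=C/CC[C@]1(C)CCc2c(C)c(O[Si](C)(C)C(C)(C)C)cc(C)c2O1 | intermediate
9 | (2R)-2,5,8-trimethyl-2-[(3E,7E)-4,8,12-trimethyltrideca-3,7,11-trien-1-yl]-3,4-dihydro-2H-chromen-6-ol | CC(C)=CCC/C(C)=C/CC/C(C)=C/CC[C@]1(C)CCc2c(C)c(O)cc(C)c2O1 | target

## Step count and least certain steps

Total step count: 6. Longest linear sequence: 5 steps (1, 2, 4, 5, 6, from compound 1); step 3 is a one-step branch from compound 4.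

Step 4 (key step). The most likely failure is slow or misdirected capture of the η3-allyl complex: the nucleophilic oxygen of 3 is flanked by bromine and methyl, and the carbon it must attack is fully substituted, so attack at the primary terminus may compete. A second risk is erosion of enantiopurity by palladium-mediated re-ionisation of the product ether, whose bromophenoxide is a good leaving group. The fallback keeps O1–C2 as the stereodefining bond but makes it intramolecular and appends the chain afterwards; it sets out from 3 and returns at 8.
- Hydroboration of commercial (2E)-3-methylpenta-2,4-dien-1-ol at its vinyl group with 9-BBN, then B-alkyl Suzuki coupling with the bromide of 3, would give (2E)-5-{5-[(tert-butyldimethylsilyl)oxy]-2-hydroxy-3,6-dimethylphenyl}-3-methylpent-2-en-1-ol F1.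
- Acylation of the primary hydroxyl with methyl chloroformate would give (2E)-5-{5-[(tert-butyldimethylsilyl)oxy]-2-hydroxy-3,6-dimethylphenyl}-3-methylpent-2-en-1-yl methyl carbonate F2.
- Intramolecular palladium-catalysed asymmetric allylic etherification (Pd2(dba)3·CHCl3, the same ligand family, AcOH, CH2Cl2), a reaction type established for 2-methyl-2-vinylchromans, would close ring B and give tert-butyl{[(2S)-2-ethenyl-2,5,8-trimethyl-3,4-dihydro-2H-chromen-6-yl]oxy}dimethylsilane F3.
- The chain would come from geranyl bromide and lithiated 1-(trimethylsilyl)propyne, giving trimethyl[(5E)-6,10-dimethylundeca-5,9-dien-1-yn-1-yl]silane F4. Desilylation (K2CO3, MeOH) would give (5E)-6,10-dimethylundeca-5,9-dien-1-yne F5, and carboalumination–iodination (AlMe3, Cp2ZrCl2, then I2) would give (1E,5E)-1-iodo-2,6,10-trimethylundeca-1,5,9-triene F6.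
- Hydroboration of the vinyl group of F3 with 9-BBN and Suzuki coupling with F6 (PdCl2(dppf), AsPh3, Cs2CO3) would give 8.

Step 5. The most likely failure is in the ring-closing coupling. Oxidative addition into an electron-rich aryl bromide with two ortho substituents may be slow, which would allow protodeboronation of the alkylborane or β-hydride elimination from the alkylpalladium intermediate. Partial loss of the silyl group under aqueous phosphate would be harmless, since it leads to 9. The fallback replaces the palladium coupling by an anionic ring closure; it sets out from 7 and returns at 8.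
- Oxidation of 7 (NaBO3·4H2O, THF/H2O) would give (3R,6E,10E)-3-{2-bromo-4-[(tert-butyldimethylsilyl)oxy]-3,6-dimethylphenoxy}-3,7,11,15-tetramethylhexadeca-6,10,14-trien-1-ol F7.
- CBr4 and PPh3 would convert it to tert-butyl{3-bromo-4-{[(3R,6E,10E)-1-bromo-3,7,11,15-tetramethylhexadeca-6,10,14-trien-3-yl]oxy}-2,5-dimethylphenoxy}dimethylsilane F8.
- Aryl bromine–lithium exchange (t-BuLi, THF, −100 °C to −78 °C) followed by warming would close ring B by intramolecular alkylation of the aryllithium (Parham cyclisation) and give 8.

Step 2. The most likely failure is oxidation of the electron-rich mono-silylated hydroquinone to the quinone with loss of the silyl group, or some bromination ortho to the silyloxy group. The fallback introduces the halogen at the quinone stage and differentiates the two hydroxyls afterwards by sterics; it sets out from 1 and returns at 3.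
- Oxidation of 1 (FeCl3, aqueous MeOH; the product is also purchasable) would give 2,5-dimethylcyclohexa-2,5-diene-1,4-dione F9.
- Conjugate addition of HBr (48% HBr, AcOH) and enolisation would give 2-bromo-3,6-dimethylbenzene-1,4-diol F10 as the only possible regioisomer.
- Silylation (TBSCl, imidazole, DMF) is expected at the hydroxyl with only one large ortho neighbour, which gives 3.

## Further compounds

F1 | step 4 | (2E)-5-{5-[(tert-butyldimethylsilyl)oxy]-2-hydroxy-3,6-dimethylphenyl}-3-methylpent-2-en-1-ol | OC/C=C(\C)CCc1c(O)c(C)cc(O[Si](C)(C)C(C)(C)C)c1C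
F2 | step 4 | (2E)-5-{5-[(tert-butyldimethylsilyl)oxy]-2-hydroxy-3,6-dimethylphenyl}-3-methylpent-2-en-1-yl methyl carbonate | COC(=O)OC/C=C(\C)CCc1c(O)c(C)cc(O[Si](C)(C)C(C)(C)C)c1C
F3 | step 4 | tert-butyl{[(2S)-2-ethenyl-2,5,8-trimethyl-3,4-dihydro-2H-chromen-6-yl]oxy}dimethylsilane | C=C[C@]1(C)CCc2c(C)c(O[Si](C)(C)C(C)(C)C)cc(C)c2O1
F4 | step 4 | trimethyl[(5E)-6,10-dimethylundeca-5,9-dien-1-yn-1-yl]silane | C[Si](C)(C)C#CCC/C=C(\C)CCC=C(C)C
F5 | step 4 | (5E)-6,10-dimethylundeca-5,9-dien-1-yne | C#CCC/C=C(\C)CCC=C(C)C
F6 | step 4 | (1E,5E)-1-iodo-2,6,10-trimethylundeca-1,5,9-triene | I/C=C(\C)CC/C=C(\C)CCC=C(C)C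
F7 | step 5 | (3R,6E,10E)-3-{2-bromo-4-[(tert-butyldimethylsilyl)oxy]-3,6-dimethylphenoxy}-3,7,11,15-tetramethylhexadeca-6,10,14-trien-1-ol | OCC[C@@](C)(CC/C=C(\C)CC/C=C(\C)CCC=C(C)C)Oc1c(Br)c(C)c(O[Si](C)(C)C(C)(C)C)cc1C
F8 | step 5 | tert-butyl{3-bromo-4-{[(3R,6E,10E)-1-bromo-3,7,11,15-tetramethylhexadeca-6,10,14-trien-3-yl]oxy}-2,5-dimethylphenoxy}dimethylsilane | BrCC[C@@](C)(CC/C=C(\C)CC/C=C(\C)CCC=C(C)C)Oc1c(Br)c(C)c(O[Si](C)(C)C(C)(C)C)cc1C
F9 | step 2 | 2,5-dimethylcyclohexa-2,5-diene-1,4-dione | CC1=CC(=O)C(C)=CC1=O
F10 | step 2 | 2-bromo-3,6-dimethylbenzene-1,4-diol | Cc1cc(O)c(C)c(Br)c1O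
A1 | alternative 1 | tert-butyldimethyl{[(2S)-2,5,8-trimethyl-2-[(phenylsulfonyl)methyl]-3,4-dihydro-2H-chromen-6-yl]oxy}silane | C[C@@]1(CS(=O)(=O)c2ccccc2)CCc2c(C)c(O[Si](C)(C)C(C)(C)C)cc(C)c2O1
A2 | alternative 1 | (2E,6E)-1-bromo-3,7,11-trimethyldodeca-2,6,10-triene | CC(C)=CCC/C(C)=C/CC/C(C)=C/CBr
A3 | alternative 1 | tert-butyldimethyl{[(2S)-2,5,8-trimethyl-2-[(3E,7E)-4,8,12-trimethyl-1-(phenylsulfonyl)trideca-3,7,11-trien-1-yl]-3,4-dihydro-2H-chromen-6-yl]oxy}silane (sulfonyl-bearing carbon as a mixture) | C[C@@]1(C(C/C=C(\C)CC/C=C(\C)CCC=C(C)C)S(=O)(=O)c2ccccc2)CCc2c(C)c(O[Si](C)(C)C(C)(C)C)cc(C)c2O1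
A4 | alternative 2 | 2,5-dimethyl-3-[(2E,6E,10E)-3,7,11,15-tetramethylhexadeca-2,6,10,14-tetraen-1-yl]benzene-1,4-diol | CC(C)=CCC/C(C)=C/CC/C(C)=C/CC/C(C)=C/Cc1c(C)c(O)cc(C)c1O
A5 | alternative 3 | 4-[(3R,6E,10E)-3-hydroxy-3,7,11,15-tetramethylhexadeca-6,10,14-trien-1-yl]-2,5-dimethylphenol | CC(C)=CCC/C(C)=C/CC/C(C)=C/CC[C@@](C)(O)CCc1cc(C)c(O)cc1C
A6 | alternative 3 | (2R)-2,6,9-trimethyl-2-[(3E,7E)-4,8,12-trimethyltrideca-3,7,11-trien-1-yl]-1-oxaspiro[4.5]deca-6,9-dien-8-one (spiro centre as a mixture) | CC(C)=CCC/C(C)=C/CC/C(C)=C/CC[C@]1(C)CCC2(O1)C=C(C)C(=O)C=C2C
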